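If the dimer step takes up the second substrate early, this flask comes down to one balance, so I tested that first.

    second substrate + partner ⇌ second product (K1 = 0.85 /M, k1 = 0.0037 /M/s)
    target ⇌ isomer of the product (K2 = 0.76, k2 = 0.0012 /s)
    starting material + partner ⇌ target (K3 = 0.71 /M, k3 = 0.0026 /M/s)
    2 second substrate → homo dimer (k4 = 0.0011 /M/s)

starting material 0.20 M; partner 0.200 M; second substrate 0.400 M; time 30 h

- the state of affairs at 30 h: stopped, and by what, or still going (the partner has run out first / all of the starting material has reacted / forward and back rates have come level / it is still moving)
- the target standing at 30 h, as a percentage of the starting material charged

- where a step has two of a species, its rate is k times that concentration squared, and two are used at each turn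
- the reaction counts as stopped when no species that holds the starting material changes by six tenths of a point or more over the second half of the time
- run time (flask): 30 h

By the dimer step alone, the first half-life of the second substrate was 0.316 h. I reckoned its second-order fall by that step to 0.00416 M at 30 h. Even with c(partner) at its charge, step 1 then held far less partner as second product than was charged. Step 3 has a forward half-life of 0.37 h at the charges, and target and isomer of the product relax in 0.0693 h. Both are far shorter than the run, so I froze these two steps as balances.

I carried one quantity, the pool constant: target plus isomer of the product, divided by c(starting material) times c(partner), at balance. It is 1.25 /M, and the target makes 56.8% of that pool.

I reckoned the target two ways. First I froze c(partner) at its charge, as in a plain binding isotherm, and got 11.4%. Then I let the pool take partner and starting material one for one, which gives the tight-binding quadratic. Its pool was 0.0343 M, so I put the target at 9.75%. The two ways parted, and the first one cheated. It held c(partner) at 0.200 M while the pool took 17.1% of that charge. I committed to the quadratic, with forward and back rates level.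

The forecast said forward and back rates have come level and 9.7%, with “starting material, target and isomer effectively at equilibrium”.

The simulation gave forward and back rates have come level and 9.72%.

Read from the standings at 30.0 h, the pool constant of this flask was 1.25 /M. I took 1.25 /M to a neighbour flask, the same flask charged with 0.80 M of partner, which is 4.00 equiv. The quadratic gave a pool of 0.0938 M. That puts the target at 26.6% and leaves 53.1% of the starting material. The neighbour flask stood at 26.6% of target, with 53.2% of the starting material left.

(The numbers of this flask are invented; the flask was simulated.)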